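**Plan**
Locants: C1 is the exocyclic methylene carbon, C2 carries the 4-methylcyclohex-3-enyl ring, C5=C6 is the Z alkene, C13 is the carbonyl carbon and C22 is the isopropyl methine. The target is (ring R, 5Z, 10R, 14R, 18S).
Enabling feature: C13 (C=O) and the adjacent tertiary centre C14 (CH–CH3, labile once the ketone exists) have only the methylenes C12 and C15 as outer neighbours. The C1=C2 and C5=C6 alkenes and the cyclohexene ring lie at least seven bonds from C13, so C14 can enter as a chiral one-carbon carbenoid while C13 stays a C–B carbon.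
Cuts: C13=O back to C13–B, then C13–C14 and C14–C15 (two boron homologations), C6–C7 (B-alkyl Suzuki–Miyaura), C5=C6 (iodo-olefination) and C3–C4 (allyllithium plus ethylene oxide).
Forward: no ring is formed, since the cyclohexene arrives with (R)-limonene. One Wittig product of (S)-citronellal is divided into the C15–C22 boronate and the C7–C13 carbamate, and the carbamate is coupled to the limonene-derived C1–C6 vinyl iodide. Both halves are then joined through the ethyl carbenoid in one flask, and the C–B bond is oxidised to the ketone.
Stereochemistry: the ring centre comes from (R)-limonene, C10 and C18 both from (S)-citronellal, and C14 from (−)-sparteine-directed deprotonation (reagent control). The 5Z geometry comes from the kinetically controlled iodo-ylide olefination and a stereoretentive coupling.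

Key step: step 10

Assumption: (S)-citronellal and (R)-limonene are bought at the highest enantiomeric purity on offer, because their purity sets the diastereomeric purity at C10, C18 and the ring centre. CIP descriptors change along the route where substituent priorities change, while the spatial arrangement stays the same.

Step 1
Reactants: 1 (S)-citronellal
Product: 2 (4S)-4,8-dimethylnona-1,7-diene
Conditions: Ph3PCH3Br, KOtBu, THF, 0 °C to rt
Reagents that add atoms: methyltriphenylphosphonium bromide, C[P+](c1ccccc1)(c1ccccc1)c1ccccc1.[Br-]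
Why: Wittig methylenation of an unhindered aldehyde should be clean, the methyl-bearing centre is β to the carbonyl group and cannot epimerise, and this one diene later supplies both C10 and C18.

Step 2
Reactants: 2 (4S)-4,8-dimethylnona-1,7-diene
Product: 3 pinacol [(4R)-4,8-dimethylnon-7-en-1-yl]boronate
Conditions: HBpin (1.1 equiv), [Ir(cod)Cl]2 (1.5 mol %), dppm (3 mol %), CH2Cl2, rt
Reagents that add atoms: pinacolborane, [H]B1OC(C)(C)C(C)(C)O1
Why: Iridium-catalysed hydroboration with pinacolborane places boron on the terminal carbon of a monosubstituted alkene and ignores the trisubstituted one, so the C15–B bond should form chemo- and regioselectively.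

Step 3
Reactants: 3 pinacol [(4R)-4,8-dimethylnon-7-en-1-yl]boronate
Product: 4 pinacol [(4R)-4,8-dimethylnonyl]boronate
Conditions: H2 (1 atm), 10 % Pd/C, EtOAc, rt
Reagents that add atoms: none
Why: Heterogeneous catalytic hydrogenation saturates the remaining trisubstituted alkene, alkyl pinacol boronates are inert to it, and the stereocentre three carbons away is out of reach of double-bond migration.

Step 4
Reactants: 2 (4S)-4,8-dimethylnona-1,7-diene
Product: 6 (4S)-4-methylhept-6-en-1-ol, via (4S)-4-methylhept-6-enal 5 (not isolated)
Conditions: O3, CH2Cl2, Sudan Red 7B as end-point dye, −78 °C; Me2S, to rt; concentrate; NaBH4, MeOH, 0 °C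
Reagents that add atoms: ozone, [O-][O+]=O
Why: In this chemoselective ozonolysis the electron-rich trisubstituted alkene takes up ozone much faster than the monosubstituted one, the dye stops the gas flow after one equivalent, and borohydride reduction of the crude aldehyde gives the C13 alcohol.

Step 5
Reactants: 6 (4S)-4-methylhept-6-en-1-ol
Product: 7 (4S)-4-methylhept-6-en-1-yl N,N-diisopropylcarbamate
Conditions: iPr2NC(O)Cl, Et3N, CH2Cl2, reflux
Reagents that add atoms: N,N-diisopropylcarbamoyl chloride, CC(C)N(C(C)C)C(=O)Cl
Why: O-Carbamoylation of a primary alcohol is the standard entry to the hindered carbamates used for directed α-lithiation, and the group withstands boranes, palladium and aqueous base.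

Step 6
Reactants: 8 (R)-limonene
Product: 10 4-[(1R)-4-methylcyclohex-3-en-1-yl]pent-4-en-1-ol, via lithiated limonene 9 (not isolated)
Conditions: nBuLi, TMEDA, 8 (1.5 equiv), hexanes, rt; ethylene oxide, THF, −78 to 0 °C; H2O
Reagents that add atoms: ethylene oxide, C1CO1
Why: Allylic metalation with nBuLi·TMEDA occurs at the isopropenyl methyl group to give a 2-substituted allyllithium with equivalent termini, which opens the epoxide by SN2 to form C3–C4 while the ring C–H is not removed and the R centre is kept.

Step 7
Reactants: 10 4-[(1R)-4-methylcyclohex-3-en-1-yl]pent-4-en-1-ol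
Product: 11 4-[(1R)-4-methylcyclohex-3-en-1-yl]pent-4-enal
Conditions: DMP, pyridine, CH2Cl2, 0 °C to rt
Reagents that add atoms: none
Why: Dess–Martin oxidation stops at the aldehyde under near-neutral conditions, so neither alkene migrates and no carbonyl-ene cyclisation is triggered.

Step 8
Reactants: 11 4-[(1R)-4-methylcyclohex-3-en-1-yl]pent-4-enal
Product: 12 (4R)-4-[(5Z)-6-iodohepta-1,5-dien-2-yl]-1-methylcyclohex-1-ene
Conditions: EtPPh3I, nBuLi, THF, rt; I2, −78 °C; NaN(SiMe3)2, −20 °C; 11, −78 to −20 °C
Reagents that add atoms: ethyltriphenylphosphonium iodide, CC[P+](c1ccccc1)(c1ccccc1)c1ccccc1.[I-]; iodine, [I][I]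
Why: In this Stork–Zhao-type Wittig olefination the non-stabilised α-iodoethylidene ylide reacts under kinetic control through the cis-oxaphosphetane, which places iodine cis to the C4 chain and should give the Z-iodoalkene from a linear aliphatic aldehyde.

Step 9
Reactants: 7 (4S)-4-methylhept-6-en-1-yl N,N-diisopropylcarbamate; 12 (4R)-4-[(5Z)-6-iodohepta-1,5-dien-2-yl]-1-methylcyclohex-1-ene
Product: 14 (4R,8Z)-4,8-dimethyl-12-[(1R)-4-methylcyclohex-3-en-1-yl]trideca-8,12-dien-1-yl N,N-diisopropylcarbamate (C1–C13 carbamate), via B-alkyl-9-BBN adduct 13 (not isolated)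
Conditions: 7 (1.1 equiv), 9-BBN (1.05 equiv), THF, rt; aq Cs2CO3; 12, Pd(dppf)Cl2 (5 mol %), AsPh3, DMF, rt
Reagents that add atoms: none
Why: In this B-alkyl Suzuki–Miyaura coupling, 9-BBN is consumed by the terminal alkene of 7 before 12 is added, oxidative addition to zerovalent palladium and reductive elimination keep the Z geometry, and fast transmetalation at rt should outrun 5-exo carbopalladation of the C1=C2 alkene.

Step 10
Reactants: 4 pinacol [(4R)-4,8-dimethylnonyl]boronate; 15 ethyl 2,4,6-triisopropylbenzoate; 14 C1–C13 carbamate
Product: 21 pinacol [(6S,10R,14R,18Z)-2,6,10,14,18-pentamethyl-22-[(1R)-4-methylcyclohex-3-en-1-yl]tricosa-18,22-dien-11-yl]boronate (C13 boronate; both C13 epimers), via lithiated benzoate 16 (not isolated), via first boronate complex 17 (not isolated), via secondary boronate 18 (not isolated), via lithiated carbamate 19 (not isolated), via second boronate complex 20 (not isolated)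
Conditions: 15 (1.5 equiv), (−)-sparteine (1.5 equiv), sBuLi (1.45 equiv), Et2O, −78 °C; 4 (1.2 equiv), −78 °C, then 35 °C; recool to −78 °C; 19 added by cannula [from 14 (1.0 equiv), sBuLi, TMEDA, Et2O, −78 °C]; MgBr2·OEt2, then reflux; H2O
Reagents that add atoms: none
Why: sBuLi with (−)-sparteine removes the pro-S proton of 15 to give the configurationally stable carbenoid (S)-16, which adds to boron of 4 with retention to form complex 17; on warming, the C15 alkyl group shifts from boron to C14 antiperiplanar to the leaving triisopropylbenzoate, so C14 is inverted, the C14–C15 bond forms and (14R)-18 results. Carbenoid 19 then binds 18 to give complex 20, and the MgBr2-assisted 1,2-metallate shift carries the intact secondary C14 group, with retention, from boron to C13 while the carbamate departs, which forms the C13–C14 bond and leaves boron on C13. The closest known reaction type is reagent-controlled lithiation–borylation (Matteson-type homologation of pinacol boronates with α-oxygenated organolithiums), which is established for repeated cycles without purification between them and for primary as well as secondary migrating groups. No ring is closed in this step. C14, the one lasting new stereocentre, is controlled solely by the chiral diamine on 16 and not by the remote centres C10 and C18, whereas C13 arises as both epimers from the achiral TMEDA complex and loses its configuration in step 12. The step needs a single insertion per cycle and lithiation of 14 next to oxygen instead of at an allylic position: the first is secured because 17 and 20 do not rearrange at −78 °C and surplus carbenoid decomposes on warming before migration sets in, the second because the carbamate carbonyl directs sBuLi to C13 at −78 °C, where the unactivated allylic C–H bonds beside C1=C2, C5=C6 and the ring alkene are not metalated.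

Step 11
Reactants: 21 C13 boronate
Product: 22 (6S,10R,14R,18Z)-2,6,10,14,18-pentamethyl-22-[(1R)-4-methylcyclohex-3-en-1-yl]tricosa-18,22-dien-11-ol (C13 carbinol; both C13 epimers)
Conditions: 30 % H2O2, 2 M NaOH, THF, 0 °C to rt
Reagents that add atoms: hydrogen peroxide, OO
Why: In this boronate oxidation hydroperoxide anion adds to boron and the C13 group migrates to oxygen, and because the oxidant is nucleophilic it leaves the three unactivated alkenes alone.

Step 12
Reactants: 22 C13 carbinol
Product: 23 (6S,10R,14R,18Z)-2,6,10,14,18-pentamethyl-22-[(1R)-4-methylcyclohex-3-en-1-yl]tricosa-18,22-dien-11-one (CNP0272027.1)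
Conditions: DMP, pyridine, CH2Cl2, 0 °C to rt
Reagents that add atoms: none
Why: Pyridine-buffered Dess–Martin oxidation converts both C13 epimers into the one ketone under non-enolising conditions, so the C14 centre, which becomes enolisable only at this point, should keep its R configuration.

**Compound list**
1 | (S)-citronellal, (3S)-3,7-dimethyloct-6-enal | C[C@@H](CCC=C(C)C)CC=O | starting material
2 | (4S)-4,8-dimethylnona-1,7-diene | C=CC[C@@H](C)CCC=C(C)C | intermediate
3 | pinacol [(4R)-4,8-dimethylnon-7-en-1-yl]boronate | CC1(C)OB(CCC[C@@H](C)CCC=C(C)C)OC1(C)C | intermediate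
4 | pinacol [(4R)-4,8-dimethylnonyl]boronate (C15–C22) | CC1(C)OB(CCC[C@@H](C)CCCC(C)C)OC1(C)C | intermediate
5 | (4S)-4-methylhept-6-enal | C=CC[C@@H](C)CCC=O | intermediate
6 | (4S)-4-methylhept-6-en-1-ol | C=CC[C@@H](C)CCCO | intermediate
7 | (4S)-4-methylhept-6-en-1-yl N,N-diisopropylcarbamate (C7–C13) | C=CC[C@@H](C)CCCOC(=O)N(C(C)C)C(C)C | intermediate
8 | (R)-limonene, (4R)-1-methyl-4-(prop-1-en-2-yl)cyclohex-1-ene | C=C(C)[C@H]1CC=C(C)CC1 | starting material
9 | 2-[(1R)-4-methylcyclohex-3-en-1-yl]prop-2-en-1-yllithium (TMEDA complex, diamine not drawn) | [Li]CC(=C)[C@H]1CC=C(C)CC1 | intermediate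
10 | 4-[(1R)-4-methylcyclohex-3-en-1-yl]pent-4-en-1-ol | C=C(CCCO)[C@H]1CC=C(C)CC1 | intermediate
11 | 4-[(1R)-4-methylcyclohex-3-en-1-yl]pent-4-enal | C=C(CCC=O)[C@H]1CC=C(C)CC1 | intermediate
12 | (4R)-4-[(5Z)-6-iodohepta-1,5-dien-2-yl]-1-methylcyclohex-1-ene (C1–C6) | C=C(CC/C=C(/C)I)[C@H]1CC=C(C)CC1 | intermediate
13 | 9-[(4R)-7-(diisopropylcarbamoyloxy)-4-methylheptyl]-9-borabicyclo[3.3.1]nonane | C1CC2CCCC(C1)B2CCC[C@@H](C)CCCOC(=O)N(C(C)C)C(C)C | intermediate
14 | (4R,8Z)-4,8-dimethyl-12-[(1R)-4-methylcyclohex-3-en-1-yl]trideca-8,12-dien-1-yl N,N-diisopropylcarbamate (C1–C13) | C=C(CC/C=C(/C)CCC[C@@H](C)CCCOC(=O)N(C(C)C)C(C)C)[C@H]1CC=C(C)CC1 | intermediate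
15 | ethyl 2,4,6-triisopropylbenzoate | CCOC(=O)c1c(C(C)C)cc(C(C)C)cc1C(C)C | starting material
16 | (1S)-1-lithioethyl 2,4,6-triisopropylbenzoate ((−)-sparteine complex, diamine not drawn) | [Li][C@@H](C)OC(=O)c1c(C(C)C)cc(C(C)C)cc1C(C)C | intermediate
17 | lithium boronate complex of 16 and 4: boron carries pinacolate, the (4R)-4,8-dimethylnonyl group and the (1S)-1-(2,4,6-triisopropylbenzoyloxy)ethyl group | [Li+].C[C@@H](OC(=O)c1c(C(C)C)cc(C(C)C)cc1C(C)C)[B-]2(CCC[C@@H](C)CCCC(C)C)OC(C)(C)C(C)(C)O2 | intermediate
18 | pinacol [(2R,6R)-6,10-dimethylundecan-2-yl]boronate (C14–C22, boron on C14) | CC1(C)OB(OC1(C)C)[C@H](C)CCC[C@@H](C)CCCC(C)C | intermediate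
19 | C13-lithiated 14 (TMEDA complex, diamine not drawn; both C13 configurations) | C=C(CC/C=C(/C)CCC[C@@H](C)CCC([Li])OC(=O)N(C(C)C)C(C)C)[C@H]1CC=C(C)CC1 | intermediate
20 | lithium boronate complex of 19 and 18: boron carries pinacolate, the (2R,6R)-6,10-dimethylundecan-2-yl group and the C13 carbon that still bears the carbamate (both C13 configurations) | [Li+].C=C(CC/C=C(/C)CCC[C@@H](C)CCC(OC(=O)N(C(C)C)C(C)C)[B-]2(OC(C)(C)C(C)(C)O2)[C@H](C)CCC[C@@H](C)CCCC(C)C)[C@H]1CC=C(C)CC1 | intermediate
21 | pinacol [(6S,10R,14R,18Z)-2,6,10,14,18-pentamethyl-22-[(1R)-4-methylcyclohex-3-en-1-yl]tricosa-18,22-dien-11-yl]boronate (both C13 epimers) | C=C(CC/C=C(/C)CCC[C@@H](C)CCC(B2OC(C)(C)C(C)(C)O2)[C@H](C)CCC[C@@H](C)CCCC(C)C)[C@H]1CC=C(C)CC1 | intermediate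
22 | (6S,10R,14R,18Z)-2,6,10,14,18-pentamethyl-22-[(1R)-4-methylcyclohex-3-en-1-yl]tricosa-18,22-dien-11-ol (both C13 epimers) | C=C(CC/C=C(/C)CCC[C@@H](C)CCC(O)[C@H](C)CCC[C@@H](C)CCCC(C)C)[C@H]1CC=C(C)CC1 | intermediate
23 | (6S,10R,14R,18Z)-2,6,10,14,18-pentamethyl-22-[(1R)-4-methylcyclohex-3-en-1-yl]tricosa-18,22-dien-11-one, CNP0272027.1 | C=C(CC/C=C(/C)CCC[C@@H](C)CCC(=O)[C@H](C)CCC[C@@H](C)CCCC(C)C)[C@H]1CC=C(C)CC1 | target

**Step count and risks**
Total step count: 12.
Longest linear sequence: 7 steps. It runs from (S)-citronellal through steps 1, 4, 5, 9, 10, 11 and 12, and is equally long from (R)-limonene through steps 6, 7, 8, 9, 10, 11 and 12.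

**Step 10.**
- Risk: lithiation of the large triene carbamate may be incomplete or may stray to allylic positions. Migration of the hindered secondary group in the crowded second complex may be slow enough for oxygen migration or reversal to compete. Material left from the first cycle may also interfere with the second.
- Fallback: it sets out from 7 and 18 and comes back at 21. The organolithium chemistry is moved ahead of the Suzuki coupling, so that the second carbenoid carries only a terminal alkene. Boronate 18 is made from 4 and 15 as in the first half of step 10, but is worked up and filtered through silica. Carbamate 7 is lithiated (sBuLi, TMEDA, Et2O, −78 °C) to (4S)-1-lithio-4-methylhept-6-en-1-yl N,N-diisopropylcarbamate F1. F1 is combined with 18 and, after MgBr2·OEt2 and reflux, should give pinacol [(4S,8R,12S)-4,8,12,16-tetramethylheptadec-1-en-7-yl]boronate F2. 9-BBN then adds to its terminal alkene to give the C7 9-BBN adduct F3. Coupling of F3 with 12 under the conditions of step 9, to which a secondary alkyl pinacol boronate is inert, gives 21.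

**Step 8.**
- Risk: the iodo-ylide may form incompletely, so that the un-iodinated ylide gives the plain ethylidene alkene. Conversion of the aldehyde may be low, and Z selectivity may erode.
- Fallback: it sets out from 8 (through 9) and comes back at 12, and it fixes the alkene geometry before the carbon chain is attached. Commercial but-2-yn-1-ol is trans-hydroaluminated with NaAlH2(OCH2CH2OMe)2 in THF and the vinylalane is quenched with I2 to give (Z)-3-iodobut-2-en-1-ol F4. An Appel reaction (CBr4, PPh3, CH2Cl2, 0 °C) converts F4 into (Z)-1-bromo-3-iodobut-2-ene F5. Lithiated limonene 9 is prepared as in step 6, with limonene in excess so that no nBuLi survives. It is alkylated with F5 at −78 °C at the unhindered CH2Br terminus, which gives 12 directly and replaces steps 6 to 8.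

**Step 4.**
- Risk: ozone may also attack the terminal alkene once the trisubstituted one is nearly consumed, and the small aldehyde may be lost by evaporation during the solvent change.
- Fallback: it sets out from 2 and comes back at 5, and it replaces ozone by a two-stage cleavage that depends on the much larger rate difference in epoxidation. mCPBA (1 equiv, CH2Cl2, 0 °C) should oxidise only the trisubstituted alkene to 2,2-dimethyl-3-[(3S)-3-methylhex-5-en-1-yl]oxirane F6. H5IO6 in THF/H2O then cleaves F6 to aldehyde 5, which is reduced to 6 as in step 4.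

**Further compounds**
F1 | step 10 | (4S)-1-lithio-4-methylhept-6-en-1-yl N,N-diisopropylcarbamate (both configurations at the lithiated carbon) | C=CC[C@@H](C)CCC([Li])OC(=O)N(C(C)C)C(C)C
F2 | step 10 | pinacol [(4S,8R,12S)-4,8,12,16-tetramethylheptadec-1-en-7-yl]boronate (C7–C22; epimers at the boron-bearing carbon) | C=CC[C@@H](C)CCC(B1OC(C)(C)C(C)(C)O1)[C@H](C)CCC[C@@H](C)CCCC(C)C
F3 | step 10 | 9-BBN adduct of F2 with the borabicyclononyl group on C7 | C1CC2CCCC(C1)B2CCC[C@@H](C)CCC(B3OC(C)(C)C(C)(C)O3)[C@H](C)CCC[C@@H](C)CCCC(C)C
F4 | step 8 | (Z)-3-iodobut-2-en-1-ol | C/C(I)=C/CO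
F5 | step 8 | (Z)-1-bromo-3-iodobut-2-ene | C/C(I)=C/CBr
F6 | step 4 | 2,2-dimethyl-3-[(3S)-3-methylhex-5-en-1-yl]oxirane (epimers at the oxirane CH) | C=CC[C@@H](C)CCC1OC1(C)C
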